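## Structural features

The target is a trans-fused decalin of the enantiomeric eudesmane series. Ring A is C1–C5 and C10; ring B is C5–C10; C14 is the methyl on C10, C15 the methyl on C4, and C11 the carbinol carbon on C7. At C1 it carries a benzylic methine C1′, which bears an isobutyl group (C2′, C3′) and a hexasubstituted 3,5-diformylphloroglucinol ring.

There are six stereocentres. C1′, C1 and the quaternary C10 are contiguous, C5 and C4 continue the chain on the other side of C10, and C7 stands alone in ring B. The C1 side chain, the C7 hydroxyisopropyl group and C15 are equatorial. The C4 hydroxyl is axial and syn-axial to C14, and the C1 side chain is cis to C14.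

The fragile groups are the two tertiary alcohols (above all the axial one, which dehydrates easily) and the vinylogous-acid aldehydes. Strong Lewis and Brønsted acids are therefore excluded once the alcohols are in place.

The real difficulty is the C1–C1′ bond. It joins two tertiary carbons, one next to a quaternary centre and the other next to a di-ortho-oxygenated arene. It lies on the more hindered face of ring A, and C1′ has no neighbouring function through which it could be controlled. C4, C5 and C7, by contrast, follow from the bias of a trans-decalin with an axial angular methyl group.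

The key step exploits the fact that C3, 1,3-related to C1 through C2, is a bare methylene in the target. A C3–O bond can therefore be spent tracelessly in a [3,3] shift that writes C1 and C1′ together. This is done before ring A exists, while C1 is still the terminus of a freely rotating (E)-alkene on C10.

## Logic of the disconnections

**24 ⇒ 23 ⇒ 21 ⇒ 20.**
- Bonds cut: the two aryl–CHO bonds; the three phenolic O–H are traced back to O–CH3.
- Reason: the aldehydes tolerate none of the carbanion, hydride and hydrogenation chemistry needed earlier.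
- Gain: the arene becomes an inert spectator with two equivalent free positions.
- Demand: both operations must run under basic, non-ionising conditions because of the tertiary alcohols. This means halogen–lithium exchange for the formyl groups and a soft nucleophile for the ethers.

**20 ⇒ 19.**
- Bond cut: C4–C15.
- Reason: an axial hydroxyl syn to C14 is what equatorial attack of a small carbon nucleophile on a C4 ketone delivers. Any oxygenation of a C4 alkene would give the other epimer.
- Gain: one stereocentre less, and C5 becomes an epimerisable, thermodynamically secured centre.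
- Demand: addition must beat enolisation.

**19 ⇒ 18 ⇒ 17.**
- Three C=C bonds are reintroduced (C2=C3, C7=C8, C2′=C3′), and then C2=C3 is cut.
- Reason: C2 and C3 carry nothing in the target, so the ring-A closure can be placed there.
- Gain: ring A disappears and C7 becomes sp2.
- Demand: the closure must choose the six-membered ring. One hydrogenation must then set C7 from the face opposite C14.

**17 ⇒ 16 ⇒ 15 ⇒ 14 ⇒ 12.**
- Bonds cut: C3–C4 (vinyl to acyl carbon) and C2′=C3′ (olefination).
- Reason: both are additions to carbonyl groups that are already present.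
- Gain: the side chain shrinks to a carboxyl group on C1′.
- Demand: the C2′ carboxyl and the C4 acyl group must be told apart.

**12 ⇒ 9 (key).**
- Bond cut: C1–C1′; the C2=C3 bond moves back to C1=C2 and C3 regains an oxygen.
- Reason: only a closed, intramolecular transition state can set C1′ relative to C1. An acyclic (E)-alkene avoids the eclipsing with axial C14 that the same shift would suffer in a finished trans-decalin.
- Gain: the hardest bond and two of the three contiguous stereocentres are traded for one ester C–O bond and one carbinol centre.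
- Demand: a geometrically pure ketene acetal and a chair transition state.
- In one sentence: ring A is not yet there when an arylacetate hung on a C3 carbinol delivers C1′ to C1.

**9 ⇒ 7 + 8, then 7 ⇒ 6 ⇒ 5 ⇒ 4.**
- Bonds cut: the ester C–O, the C3–H bond (reagent-controlled reduction) and C1=C2 (olefination of the C1 aldehyde).
- Gain: an achiral acid and a monocyclic aldehyde ester.
- Demand: (E)-geometry, and a C3 configuration that is independent of the ring.

**4 ⇒ 2 + 3.**
- Bonds cut: C5–C6 and C9–C10.
- Reason: C10 carries a formyl carbon (C1) and a methyl group, which is the substitution of an α-methyl enal. C4 and C1 are trans on adjacent carbons, which is the geometry of an (E)-alkene.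
- Gain: ring B, the quaternary centre and the future trans ring fusion come from two achiral pieces.
- Demand: catalyst control of the C10 face, and para regiochemistry.

**2 ⇒ 1.**
- Bonds cut: the C8=C9 unit is removed as ethylene.
- Gain: a catalogue alkyne.
- Demand: none beyond clean cross metathesis.

## Other disconnections considered

**Alternative 1:** (the first that comes to mind) cut C1–C1′ in the finished decalin as nucleophile plus benzylic electrophile.
- Forward key step: vinylogous Mukaiyama-type alkylation of the silyl dienol ether A1 with the cation released from the benzylic alcohol A2, giving A3.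
- Ground for rejection: the electrophile must approach C1 anti to the axial C14. The bond therefore forms on the wrong face and C1 has to be corrected afterwards.
- The transition state is open, so nothing orders C1′.
- A complete eudesmane synthesis is needed before the difficult bond is even attempted.

**Alternative 2:** cut C1–C1′, C5–C10 and C4–O at once (biomimetic).
- Forward key step: addition of the ten-membered dienol A4 to the o-quinone methide A5, transannular closure and capture of the C4 cation by water.
- Ground for rejection: the cation should be captured anti to the C5–C10 bond just formed, from the equatorial side. That leads to the C4 epimer A6 and not to 24.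
- A4 is prone to Cope rearrangement and is not available in this enantiomeric series.
- Hetero-Diels–Alder addition competes, and C1′ is again left to chance.

**Alternative 3:** cut C1–C1′ as a union of two carbanion equivalents.
- Forward key step: Zweifel olefination of the C1 vinyllithium A7 with the enantioenriched benzylic boronic ester A8 to give A9, followed by hydrogenation anti to C14.
- This is stereospecific at C1′, but the ate complex has to form between a di-ortho-substituted secondary boronate and a vinyllithium next to a quaternary carbon.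
- The boron–iodine elimination has to occur within a six-membered ring.
- A7 presupposes a decalin with a C1 ketone and the C4 carbinol already in place, which costs more steps than the chosen plan.

Key step: step 7

Assumption: compounds 1, 3 and 8 are taken as catalogue chemicals, and the atom numbers of the target (C1–C15, C1′–C3′) are used for all intermediates.

## Route

Step 1
Reactants: 1 trimethyl[(2-methylbut-3-yn-2-yl)oxy]silane
Product: 2 trimethyl[(2-methyl-3-methylidenepent-4-en-2-yl)oxy]silane (a 2-substituted buta-1,3-diene)
Conditions: ethylene (1 atm), second-generation Grubbs catalyst RuCl2(=CHPh)(PCy3)(H2IMes) (3 mol %), CH2Cl2, 40 °C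
Reagents that add atoms: ethylene, C=C
Why: Enyne cross metathesis of a terminal propargylic ether with ethylene, a standard entry to 2-substituted butadienes; no stereocentre is formed and the silyl ether keeps the oxygen from binding ruthenium.

Step 2
Reactants: 2 trimethyl[(2-methyl-3-methylidenepent-4-en-2-yl)oxy]silane; 3 ethyl (E)-3-methyl-4-oxobut-2-enoate
Product: 4 ethyl (1S,6S)-6-formyl-6-methyl-3-[2-(trimethylsilyloxy)propan-2-yl]cyclohex-3-ene-1-carboxylate (C5 S and C10 S; CHO trans to CO2Et)
Conditions: (R)-3,3-diphenyl-1-(2-methylphenyl)tetrahydro-1H,3H-pyrrolo[1,2-c][1,3,2]oxazaborole protonated by Tf2NH (15 mol %), CH2Cl2, −78 → −40 °C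
Reagents that add atoms: none
Why: Enantioselective Diels–Alder reaction of an α-methyl enal under cationic oxazaborolidine catalysis; boron binds the formyl oxygen, so C5 (β to CHO) bonds to the diene CH2 next to the substituted carbon and the side chain ends on C7, para to C10. The (E)-geometry of 3 is copied into the trans relation of C1 and C4 (future trans ring fusion), and in the formyl C–H···O bound complex the (R)-catalyst covers the Re face of C10, so the quaternary centre is set by the reagent.

Step 3
Reactants: 4 ethyl (1S,6S)-6-formyl-6-methyl-3-[2-(trimethylsilyloxy)propan-2-yl]cyclohex-3-ene-1-carboxylate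
Product: 5 ethyl (1S,6R)-6-methyl-6-[(E)-3-oxobut-1-enyl]-3-[2-(trimethylsilyloxy)propan-2-yl]cyclohex-3-ene-1-carboxylate
Conditions: Ph3P=CHC(O)CH3, toluene, 100 °C
Reagents that add atoms: 1-(triphenylphosphoranylidene)propan-2-one, CC(=O)C=P(c1ccccc1)(c1ccccc1)c1ccccc1
Why: Wittig olefination with a stabilised ylide should give the (E)-enone; the aldehyde has no α-hydrogen, so the heating that its neopentyl position requires does no harm. The change of the C10 descriptor is a priority effect only.

Step 4
Reactants: 5 ethyl (1S,6R)-6-methyl-6-[(E)-3-oxobut-1-enyl]-3-[2-(trimethylsilyloxy)propan-2-yl]cyclohex-3-ene-1-carboxylate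
Product: 6 ethyl (1S,6R)-6-[(1E,3S)-3-hydroxybut-1-enyl]-6-methyl-3-[2-(trimethylsilyloxy)propan-2-yl]cyclohex-3-ene-1-carboxylate
Conditions: (R)-2-methyl-CBS-oxazaborolidine (15 mol %), BH3·SMe2, THF, −30 °C; MeOH
Reagents that add atoms: none
Why: Corey–Bakshi–Shibata reduction of an (E)-enone, with the alkenyl group as the large and methyl as the small substituent; the (R)-catalyst should give the (3S)-carbinol by reagent control, far from the ring stereocentres. At this temperature the ester and the hindered trisubstituted alkene are not touched.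

Step 5
Reactants: 6 ethyl (1S,6R)-6-[(1E,3S)-3-hydroxybut-1-enyl]-6-methyl-3-[2-(trimethylsilyloxy)propan-2-yl]cyclohex-3-ene-1-carboxylate
Product: 7 (1S,6R)-6-[(1E,3S)-3-hydroxybut-1-enyl]-N-methoxy-N,6-dimethyl-3-[2-(trimethylsilyloxy)propan-2-yl]cyclohex-3-ene-1-carboxamide
Conditions: MeNH(OMe)·HCl, iPrMgCl, THF, −20 → 0 °C
Reagents that add atoms: N,O-dimethylhydroxylamine hydrochloride, CNOC.Cl
Why: Aminolysis of the ester by the magnesium amide (Weinreb amide synthesis), done here while C4 is least crowded; it makes C4 inert to borohydride and ylide and ready for a single vinyl addition. C5 keeps its configuration because the trans-diequatorial arrangement is also the stable one.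

Step 6
Reactants: 7 (1S,6R)-6-[(1E,3S)-3-hydroxybut-1-enyl]-N-methoxy-N,6-dimethyl-3-[2-(trimethylsilyloxy)propan-2-yl]cyclohex-3-ene-1-carboxamide; 8 2-(2,4,6-trimethoxyphenyl)acetic acid
Product: 9 (2,4,6-trimethoxyphenyl)acetate of alcohol 7 (3S 5S 10R)
Conditions: DCC, DMAP (cat.), CH2Cl2, 0 °C → rt
Reagents that add atoms: none
Why: Steglich esterification of an unhindered secondary allylic alcohol with retention at C3; no other free hydroxyl is present.

Step 7
Reactants: 9 (2,4,6-trimethoxyphenyl)acetate of alcohol 7
Product: 12 (2R,3R,4E)-3-{(1R,6S)-4-(2-hydroxypropan-2-yl)-6-[methoxy(methyl)carbamoyl]-1-methylcyclohex-3-enyl}-2-(2,4,6-trimethoxyphenyl)hex-4-enoic acid (1′R 1R 5S 10R), via ketene acetal 10 (not isolated), via silyl ester 11 (not isolated)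
Conditions: LDA (1.15 equiv), THF–DMPU 4:1, −78 °C; TBSCl; −78 → 65 °C; then 10% aq citric acid, MeOH, rt
Reagents that add atoms: tert-butyldimethylsilyl chloride, CC(C)(C)[Si](C)(C)Cl (silyl group of 10 and 11 only, lost again on work-up)
Why: Deprotonation of the arylacetate in THF–DMPU should give the enolate with aryl cis to O–Li, because allylic 1,3-strain between the di-ortho-substituted arene and the alkoxy group disfavours the other isomer, and O-silylation freezes it as the (Z)-silyl ketene acetal 10. On warming, 10 undergoes a concerted suprafacial [3,3]-sigmatropic shift (Ireland–Claisen rearrangement; closest known cases are acyclic (E)-allylic arylacetates and propionates) that breaks C3–O, makes C1–C1′ and moves the double bond to C2=C3. No ring is closed; the array C1′–C(OSi)–O–C3–C2–C1 should adopt a chair because a boat would eclipse the two largest groups, the arene and the ring-B quaternary carbon. C1 is set by chirality transfer: with the C3 methyl group equatorial only one face of the (E)-alkene is within reach, so (3S) becomes (1R) whatever small bias C10 exerts. C1′ is set by the ketene acetal geometry: aryl trans to the allylic oxygen is equatorial, and together with the equatorial C10 substituent this gives the (1′R,1R) pair. The selectivities needed are geometric purity of 10 and chair over boat; chemoselectivity is secured because the arylacetate C–H is by far the most acidic one (C5–H of the amide is tertiary and shielded) and only one allylic ester is present. The new (E)-propenyl group is the handle for ring A and the carboxyl carbon is C2′. Citric acid in methanol then cleaves the silyl ester and the trimethylsilyl ether without ionising the tertiary allylic alcohol.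

Step 8
Reactants: 12 acid (1′R 1R 5S 10R)
Product: 14 primary alcohol (C2′H2OH in place of CO2H; otherwise as 12), via acyl imidazolide 13 (not isolated)
Conditions: CDI, THF, rt; then NaBH4, H2O, 0 °C
Reagents that add atoms: 1,1′-carbonyldiimidazole, O=C(n1ccnc1)n1ccnc1 (imidazolyl group of 13 only)
Why: Activation as the acyl imidazolide and borohydride reduction distinguishes the acid from the Weinreb amide, which borohydride does not reduce; alkenes and the tertiary alcohol are inert. The activated acid has a single electrophilic carbonyl, which matters for so hindered an acid.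

Step 9
Reactants: 14 primary alcohol
Product: 15 aldehyde (C2′HO; 1′R 1R 5S 10R)
Conditions: Dess–Martin periodinane, CH2Cl2, 0 °C → rt
Reagents that add atoms: none
Why: Dess–Martin oxidation under near-neutral conditions; the tertiary alcohol cannot be oxidised, and the crowded α-aryl aldehyde, whose arene is twisted out of conjugation, should not enolise.

Step 10
Reactants: 15 aldehyde
Product: 16 isobutenyl compound (C1′–CH=C(CH3)2; 1′R 1R 5S 10R)
Conditions: iPrPPh3I, n-BuLi, THF, 0 °C; then 15, −78 °C → rt
Reagents that add atoms: isopropyltriphenylphosphonium iodide, CC(C)[P+](c1ccccc1)(c1ccccc1)c1ccccc1.[I-]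
Why: Wittig olefination with a non-stabilised ylide; addition to the aldehyde at low temperature is faster than deprotonation at C1′ and than any attack on the amide. Excess ylide covers the free hydroxyl.

Step 11
Reactants: 16 isobutenyl compound
Product: 17 vinyl ketone (C4(=O)–CH=CH2; 1′R 1R 5S 10R)
Conditions: CH2=CHMgBr, THF, −20 → 0 °C; inverse quench into cold aq NaHSO4
Reagents that add atoms: vinylmagnesium bromide, C=C[Mg]Br
Why: Weinreb ketone synthesis; the chelated tetrahedral intermediate prevents a second addition. The acidic inverse quench protonates the released amine before it can add to the enone.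

Step 12
Reactants: 17 vinyl ketone
Product: 18 (1R,5S,10R)-Δ2,Δ7-dien-4-one decalin bearing the (1′R)-1-aryl-3-methylbut-2-enyl group at C1 and the hydroxyisopropyl group at C7
Conditions: second-generation Hoveyda–Grubbs catalyst RuCl2(=CH-C6H4-2-OiPr)(H2IMes) (5 mol %), toluene (0.005 M), 80 °C
Reagents that add atoms: none
Why: Ring-closing metathesis of an enone with a propenyl group; C1 and C4 are trans-diequatorial neighbours on ring B, so the six-membered ring A closes as a trans-decalin with loss of propene. The ring-B alkene is trisubstituted and shielded, and closure onto the isobutenyl group would need a seven-membered ring.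

Step 13
Reactants: 18 dienone
Product: 19 (1′R,1R,5S,7S,10R)-4-ketone (saturated decalone with isobutyl side chain and equatorial hydroxyisopropyl group)
Conditions: H2 (4 atm), 10% Pd/C, EtOAc, Et3N (trace), rt
Reagents that add atoms: none
Why: Heterogeneous hydrogenation of all three C=C bonds; the trans-decalin adsorbs on the face opposite the axial C14, so hydrogen reaches C7 from that face and the hydroxyisopropyl group becomes equatorial and cis to C14. C1′, C1 and C10 are not touched, and C5 stays in its more stable trans form.

Step 14
Reactants: 19 4-ketone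
Product: 20 (1′R,1R,4R,5S,7S,10R)-diol with the 2,4,6-trimethoxyphenyl group (target skeleton without formyl groups and as the trimethyl ether)
Conditions: MeLi (excess), Et2O–THF, −78 → 0 °C; aq NH4Cl
Reagents that add atoms: methyllithium, [Li]C
Why: 1,2-Addition of a small organolithium to a decalone; axial approach is blocked by the 1,3-related axial C14, so methyl enters equatorially and the hydroxyl ends axial, cis to C14, as required. The C11 alkoxide is a spectator.

Step 15
Reactants: 20 diol
Product: 21 3,5-dibromo-2,4,6-trimethoxyphenyl analogue of 20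
Conditions: NBS (2.1 equiv), CH2Cl2, −20 → 0 °C, dark
Reagents that add atoms: N-bromosuccinimide, O=C1CCC(=O)N1Br
Why: Electrophilic aromatic bromination of a 1,3,5-trialkoxybenzene; only the two equivalent free positions can react, and the conditions are neutral for the tertiary alcohols.

Step 16
Reactants: 21 dibromide
Product: 23 3,5-diformyl-2,4,6-trimethoxyphenyl analogue of 20, via tetralithio species 22 (not isolated)
Conditions: t-BuLi (6.5 equiv), THF, −78 °C; DMF, −78 °C → rt; aq NH4Cl
Reagents that add atoms: N,N-dimethylformamide, CN(C)C=O; tert-butyllithium, [Li]C(C)(C)C (lithium of 22 only)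
Why: Double bromine–lithium exchange made irreversible by the second equivalent of t-BuLi per bromine, each aryllithium being flanked and stabilised by two methoxy groups; formylation with DMF follows. The alcohols are protected as their lithium alkoxides, so no acid ever meets them.

Step 17
Reactants: 23 dialdehyde trimethyl ether
Product: 24 target CNP0409870.6 (1′R,1R,4R,5S,7S,10R)
Conditions: NaSEt (excess), DMF, 100 °C; cold dilute HCl to pH 4
Reagents that add atoms: none
Why: SN2 demethylation of aryl methyl ethers by a thiolate; every methoxy group is ortho or para to a formyl group, which makes each phenoxide a good leaving group. The basic medium leaves both tertiary alcohols and all stereocentres untouched.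

## Compound list

1 | trimethyl[(2-methylbut-3-yn-2-yl)oxy]silane | C#CC(C)(C)O[Si](C)(C)C | starting material
2 | trimethyl[(2-methyl-3-methylidenepent-4-en-2-yl)oxy]silane | C=CC(=C)C(C)(C)O[Si](C)(C)C | intermediate
3 | ethyl (E)-3-methyl-4-oxobut-2-enoate | CCOC(=O)/C=C(\C)C=O | starting material
4 | ethyl (1S,6S)-6-formyl-6-methyl-3-[2-(trimethylsilyloxy)propan-2-yl]cyclohex-3-ene-1-carboxylate | CCOC(=O)[C@H]1CC(C(C)(C)O[Si](C)(C)C)=CC[C@]1(C)C=O | intermediate
5 | ethyl (1S,6R)-6-methyl-6-[(E)-3-oxobut-1-enyl]-3-[2-(trimethylsilyloxy)propan-2-yl]cyclohex-3-ene-1-carboxylate | CCOC(=O)[C@H]1CC(C(C)(C)O[Si](C)(C)C)=CC[C@]1(C)/C=C/C(C)=O | intermediate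
6 | ethyl (1S,6R)-6-[(1E,3S)-3-hydroxybut-1-enyl]-6-methyl-3-[2-(trimethylsilyloxy)propan-2-yl]cyclohex-3-ene-1-carboxylate | CCOC(=O)[C@H]1CC(C(C)(C)O[Si](C)(C)C)=CC[C@]1(C)/C=C/[C@H](C)O | intermediate
7 | (1S,6R)-6-[(1E,3S)-3-hydroxybut-1-enyl]-N-methoxy-N,6-dimethyl-3-[2-(trimethylsilyloxy)propan-2-yl]cyclohex-3-ene-1-carboxamide | CON(C)C(=O)[C@H]1CC(C(C)(C)O[Si](C)(C)C)=CC[C@]1(C)/C=C/[C@H](C)O | intermediate
8 | 2-(2,4,6-trimethoxyphenyl)acetic acid | COc1cc(OC)c(CC(=O)O)c(OC)c1 | starting material
9 | (2,4,6-trimethoxyphenyl)acetate of 7 (3S,5S,10R) | CON(C)C(=O)[C@H]1CC(C(C)(C)O[Si](C)(C)C)=CC[C@]1(C)/C=C/[C@H](C)OC(=O)Cc2c(OC)cc(OC)cc2OC | intermediate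
10 | (Z)-O-tert-butyldimethylsilyl ketene acetal of 9 (aryl cis to OSi, trans to the allylic oxygen) | CON(C)C(=O)[C@H]1CC(C(C)(C)O[Si](C)(C)C)=CC[C@]1(C)/C=C/[C@H](C)O/C(O[Si](C)(C)C(C)(C)C)=C/c2c(OC)cc(OC)cc2OC | intermediate
11 | tert-butyldimethylsilyl ester of 12 still carrying the C11 trimethylsilyl ether | CC(C)(C)[Si](C)(C)OC(=O)[C@@H](c2c(OC)cc(OC)cc2OC)[C@@H](/C=C/C)[C@@]1(C)CC=C(C(C)(C)O[Si](C)(C)C)C[C@@H]1C(=O)N(C)OC | intermediate
12 | (2R,3R,4E)-3-{(1R,6S)-4-(2-hydroxypropan-2-yl)-6-[methoxy(methyl)carbamoyl]-1-methylcyclohex-3-enyl}-2-(2,4,6-trimethoxyphenyl)hex-4-enoic acid | OC(=O)[C@@H](c2c(OC)cc(OC)cc2OC)[C@@H](/C=C/C)[C@@]1(C)CC=C(C(C)(C)O)C[C@@H]1C(=O)N(C)OC | intermediate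
13 | acyl imidazolide of 12 | O=C(n3ccnc3)[C@@H](c2c(OC)cc(OC)cc2OC)[C@@H](/C=C/C)[C@@]1(C)CC=C(C(C)(C)O)C[C@@H]1C(=O)N(C)OC | intermediate
14 | primary alcohol from 12 (C2′H2OH; 1′R,1R,5S,10R) | OC[C@@H](c2c(OC)cc(OC)cc2OC)[C@@H](/C=C/C)[C@@]1(C)CC=C(C(C)(C)O)C[C@@H]1C(=O)N(C)OC | intermediate
15 | aldehyde (C2′HO; 1′R,1R,5S,10R) | O=C[C@@H](c2c(OC)cc(OC)cc2OC)[C@@H](/C=C/C)[C@@]1(C)CC=C(C(C)(C)O)C[C@@H]1C(=O)N(C)OC | intermediate
16 | isobutenyl Weinreb amide (1′R,1R,5S,10R) | CC(C)=C[C@@H](c2c(OC)cc(OC)cc2OC)[C@@H](/C=C/C)[C@@]1(C)CC=C(C(C)(C)O)C[C@@H]1C(=O)N(C)OC | intermediate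
17 | vinyl ketone (1′R,1R,5S,10R) | CC(C)=C[C@@H](c2c(OC)cc(OC)cc2OC)[C@@H](/C=C/C)[C@@]1(C)CC=C(C(C)(C)O)C[C@@H]1C(=O)C=C | intermediate
18 | trans-fused Δ2,Δ7-dien-4-one with (1′R)-1-aryl-3-methylbut-2-enyl group at C1 (1R,5S,10R) | CC(C)=C[C@@H](c3c(OC)cc(OC)cc3OC)[C@H]1C=CC(=O)[C@H]2CC(C(C)(C)O)=CC[C@]12C | intermediate
19 | saturated 4-ketone (1′R,1R,5S,7S,10R) | CC(C)C[C@@H](c3c(OC)cc(OC)cc3OC)[C@H]1CCC(=O)[C@H]2C[C@@H](C(C)(C)O)CC[C@]12C | intermediate
20 | 4,11-diol with 2,4,6-trimethoxyphenyl group (1′R,1R,4R,5S,7S,10R) | CC(C)C[C@@H](c3c(OC)cc(OC)cc3OC)[C@H]1CC[C@@](C)(O)[C@H]2C[C@@H](C(C)(C)O)CC[C@]12C | intermediate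
21 | 3,5-dibromo-2,4,6-trimethoxyphenyl analogue of 20 | CC(C)C[C@@H](c3c(OC)c(Br)c(OC)c(Br)c3OC)[C@H]1CC[C@@](C)(O)[C@H]2C[C@@H](C(C)(C)O)CC[C@]12C | intermediate
22 | 3,5-dilithioarene bis(lithium alkoxide) from 21 | CC(C)C[C@@H](c3c(OC)c([Li])c(OC)c([Li])c3OC)[C@H]1CC[C@@](C)(O[Li])[C@H]2C[C@@H](C(C)(C)O[Li])CC[C@]12C | intermediate
23 | 3,5-diformyl-2,4,6-trimethoxyphenyl analogue of 20 | CC(C)C[C@@H](c3c(OC)c(C=O)c(OC)c(C=O)c3OC)[C@H]1CC[C@@](C)(O)[C@H]2C[C@@H](C(C)(C)O)CC[C@]12C | intermediate
24 | CNP0409870.6 (1′R,1R,4R,5S,7S,10R) | CC(C)C[C@@H](c1c(O)c(C=O)c(O)c(C=O)c1O)[C@H]1CC[C@@](C)(O)[C@H]2C[C@@H](C(C)(C)O)CC[C@]12C | target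

## Step count and least certain steps

Total step count: 17. Longest linear sequence: 17 steps (1 → 24); compounds 3 and 8 enter directly.

**Step 7 (key step).**
- Most likely failure: erosion of the ketene acetal geometry during enolisation, or partial leakage through a boat. Either would lower control at C1′ while C1 stays secure.
- Second risk: a rearrangement slowed by the two bulky termini, which gives the ketene acetal time to be lost by C-silylation or adventitious hydrolysis.
- Fallback (sets out from 7, returns at 15): the enol geometry is fixed outside the substrate.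
  - Takai olefination of 2,4,6-trimethoxybenzaldehyde (CHI3, chromium dichloride CrCl2, THF) gives (E)-2-(2-iodoethenyl)-1,3,5-trimethoxybenzene F1.
  - Copper-catalysed C–O coupling of 7 with F1 (copper iodide CuI, 3,4,7,8-tetramethyl-1,10-phenanthroline, Cs2CO3, toluene, 110 °C) should give, with retention, the allyl (E)-2-arylvinyl ether F2.
  - In F2 the aryl group is trans to oxygen by construction. It rearranges in the same pot through the same chair (aliphatic Claisen rearrangement) to the aldehyde silyl ether F3.
  - Citric acid in methanol then gives 15. Steps 6, 8 and 9 become unnecessary; the price is exposure of an α-aryl aldehyde to warm carbonate.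

**Step 2.**
- Most likely failure: partial regiochemical control by the ester instead of the formyl group, incomplete shielding of one face, and loss of the trimethylsilyl group to the strongly acidic catalyst with consequent catalyst deactivation.
- Fallback (sets out from 2 and 3, returns at 6): absolute control is moved to the reduction.
  - An achiral Lewis acid (dimethylaluminium chloride Me2AlCl, CH2Cl2, −78 °C) gives 4 together with its enantiomer F4.
  - Step 3 gives 5 and the enantiomeric enone F5.
  - Step 4, being reagent controlled, turns both into (3S)-carbinols, namely 6 and its diastereomer F6. These are separated by chromatography, so no extra step is needed.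

**Step 12.**
- Most likely failure: slow initiation, because one alkene is electron poor and the other is branched at its allylic carbon. Intermolecular metathesis and catalyst decay could then compete.
- Fallback (sets out from 17, returns at 18): the electron-poor partner is removed.
  - Luche reduction (NaBH4, CeCl3·7H2O, MeOH) gives the allylic alcohol F7 as a C4 epimer mixture.
  - Ring-closing metathesis of this more reactive diene gives the cyclohexenol F8.
  - Oxidation with MnO2 gives 18.

**Step 13.**
- Most likely failure: hydrogenolysis or transposition of the tertiary allylic alcohol on palladium, double-bond migration before reduction, and incomplete facial selectivity at C7.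
- Fallback (sets out from 18, returns at 19; no new compound, F0): radical hydrogen-atom-transfer hydrogenation with Mn(dpm)3, PhSiH3 and t-BuOOH in iPrOH. It passes through a tertiary C7 radical, gives the thermodynamically preferred equatorial substituent, and does not cleave allylic C–O bonds.

**Step 16.**
- Most likely failure: an incomplete second exchange on a ring that is already anionic, or proton capture before DMF arrives. Either leads to partial formylation.
- Fallback (sets out from 21, returns at 23): one position at a time.
  - Single exchange (n-BuLi, 3.1 equiv) and DMF give the bromo aldehyde F9.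
  - HC(OMe)3 with PPTS in MeOH gives the dimethyl acetal F10.
  - A second exchange and DMF give the aldehyde acetal F11.
  - Wet acetone with PPTS gives 23.

**Step 17.**
- Most likely failure: stalling after the first or second cleavage as negative charge builds up on the ring, and reversible thiolate addition to the aldehydes.
- Fallback (sets out from 23, returns at 24; no new compound, F0): chelation-assisted cleavage with magnesium diiodide etherate MgI2·OEt2 in toluene. The formyl oxygen and the neighbouring methoxy oxygen bind magnesium and iodide removes the methyl group. This is a different mechanism that works on each ortho-formyl ether independently of the charge on the ring.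

## Further compounds

F1 | step 7 | (E)-2-(2-iodoethenyl)-1,3,5-trimethoxybenzene | COc1cc(OC)c(/C=C/I)c(OC)c1
F2 | step 7 | allyl (E)-2-(2,4,6-trimethoxyphenyl)vinyl ether of 7 | CON(C)C(=O)[C@H]1CC(C(C)(C)O[Si](C)(C)C)=CC[C@]1(C)/C=C/[C@H](C)O/C=C/c2c(OC)cc(OC)cc2OC
F3 | step 7 | C11 trimethylsilyl ether of 15 | O=C[C@@H](c2c(OC)cc(OC)cc2OC)[C@@H](/C=C/C)[C@@]1(C)CC=C(C(C)(C)O[Si](C)(C)C)C[C@@H]1C(=O)N(C)OC
F4 | step 2 | enantiomer of 4 | CCOC(=O)[C@@H]1CC(C(C)(C)O[Si](C)(C)C)=CC[C@@]1(C)C=O
F5 | step 2 | enantiomer of 5 | CCOC(=O)[C@@H]1CC(C(C)(C)O[Si](C)(C)C)=CC[C@@]1(C)/C=C/C(C)=O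
F6 | step 2 | (3S)-carbinol of the enantiomeric ring series (diastereomer of 6) | CCOC(=O)[C@@H]1CC(C(C)(C)O[Si](C)(C)C)=CC[C@@]1(C)/C=C/[C@H](C)O
F7 | step 12 | allylic alcohol from 17 (C4 epimers) | CC(C)=C[C@@H](c2c(OC)cc(OC)cc2OC)[C@@H](/C=C/C)[C@@]1(C)CC=C(C(C)(C)O)C[C@@H]1C(O)C=C
F8 | step 12 | Δ2-en-4-ol decalin (C4 epimers) | CC(C)=C[C@@H](c3c(OC)cc(OC)cc3OC)[C@H]1C=CC(O)[C@H]2CC(C(C)(C)O)=CC[C@]12C
F0 | step 13 | none | none
F9 | step 16 | 3-bromo-5-formyl-2,4,6-trimethoxyphenyl analogue of 20 | CC(C)C[C@@H](c3c(OC)c(C=O)c(OC)c(Br)c3OC)[C@H]1CC[C@@](C)(O)[C@H]2C[C@@H](C(C)(C)O)CC[C@]12C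
F10 | step 16 | dimethyl acetal of F9 | CC(C)C[C@@H](c3c(OC)c(C(OC)OC)c(OC)c(Br)c3OC)[C@H]1CC[C@@](C)(O)[C@H]2C[C@@H](C(C)(C)O)CC[C@]12C
F11 | step 16 | 3-(dimethoxymethyl)-5-formyl-2,4,6-trimethoxyphenyl analogue of 20 | CC(C)C[C@@H](c3c(OC)c(C(OC)OC)c(OC)c(C=O)c3OC)[C@H]1CC[C@@](C)(O)[C@H]2C[C@@H](C(C)(C)O)CC[C@]12C
F0 | step 17 | none | none
A1 | alternative 1 | tert-butyldimethylsilyl dienol ether of the side-chain-free Δ2-en-4-one decalin | C1=CC=C(O[Si](C)(C)C(C)(C)C)[C@H]2C[C@@H](C(C)(C)O)CC[C@]12C
A2 | alternative 1 | 3-methyl-1-(2,4,6-trimethoxyphenyl)butan-1-ol | CC(C)CC(O)c1c(OC)cc(OC)cc1OC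
A3 | alternative 1 | γ-alkylated enone with the side chain trans to C14 and C1′ undefined | CC(C)CC(c3c(OC)cc(OC)cc3OC)[C@@H]1C=CC(=O)[C@H]2C[C@@H](C(C)(C)O)CC[C@]12C
A4 | alternative 2 | (7S)-(1(10)E,4E)-germacra-1(10),4-dien-11-ol | CC(C)(O)[C@H]1CC/C(C)=C/CC/C(C)=C/C1
A5 | alternative 2 | o-quinone methide from 2,4,6-trihydroxyisophthalaldehyde and 3-methylbutanal | CC(C)CC=C1C(=O)C(C=O)=C(O)C(C=O)=C1O
A6 | alternative 2 | C4 epimer of 24 (equatorial hydroxyl, C1′ undefined) | CC(C)CC(c1c(O)c(C=O)c(O)c(C=O)c1O)[C@H]1CC[C@](C)(O)[C@H]2C[C@@H](C(C)(C)O)CC[C@]12C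
A7 | alternative 3 | C1-lithio-Δ1-decalin with both tertiary alcohols as triethylsilyl ethers | [Li]C1=CC[C@@](C)(O[Si](CC)(CC)CC)[C@H]2C[C@@H](C(C)(C)O[Si](CC)(CC)CC)CC[C@]12C
A8 | alternative 3 | pinacol 3-methyl-1-(2,4,6-trimethoxyphenyl)butylboronate (configuration of C1′ as in 24) | CC(C)C[C@@H](c1c(OC)cc(OC)cc1OC)B1OC(C)(C)C(C)(C)O1
A9 | alternative 3 | Δ1-alkene from the Zweifel coupling | CC(C)C[C@@H](c3c(OC)cc(OC)cc3OC)C1=CC[C@@](C)(O[Si](CC)(CC)CC)[C@H]2C[C@@H](C(C)(C)O[Si](CC)(CC)CC)CC[C@]12C
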